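**Retrosynthetic overview**
1. Target 14 ⇒ bis-benzyl 5-O-methyl flavonol 13 by one Lewis-acid deprotection (two OBn, the peri 5-OMe).
2. 13 ⇒ salicylaldehyde 4 (ring A) + arylglyoxal 11 (ring B): C3–C4 and O1–C2 are made in one operation by a new Rh(III)-catalysed acyl C–H addition to the glyoxal C=O, followed by cyclodehydration.
3. 4 ⇐ 1,2,3,5-tetramethoxybenzene 1 (Vilsmeier formylation, selective ortho-demethylation).
4. 11 ⇐ O-benzylisovanillin 5 (Dakin oxidation, benzylation, Friedel–Crafts acetylation, Riley oxidation).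
5. Ring order: rings A and B are bought as arenes; the pyranone ring C is formed last, in the key step.

Assumption: the target, 2-(2,4-dihydroxy-5-methoxyphenyl)-3,5-dihydroxy-7,8-dimethoxy-4H-chromen-4-one, has no stereocentre and no configurationally stable axis, so "single enantiomer" needs no stereocontrol; 1 and 5 are taken as commercial.

**Route**

Step 1
Reactants: 1 1,2,3,5-tetramethoxybenzene
Product: 3 2,3,4,6-tetramethoxybenzaldehyde, via aryl iminium chloride 2 (not isolated)
Conditions: POCl3 (1.3 equiv), DMF, 0 → 70 °C; then H2O, rt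
Reagents that add atoms: N,N-dimethylformamide CN(C)C=O; water O
Why: Vilsmeier–Haack formylation; the two free positions of 1 are equivalent and each is ortho, ortho and para to methoxy groups, so a single aldehyde forms after hydrolysis of iminium 2.

Step 2
Reactants: 3 2,3,4,6-tetramethoxybenzaldehyde
Product: 4 2-hydroxy-3,4,6-trimethoxybenzaldehyde
Conditions: BCl3 (1.1 equiv), CH2Cl2, −78 → −10 °C; then H2O
Reagents that add atoms: none
Why: Chelation-controlled Lewis-acid ortho-demethylation; boron bound to the formyl oxygen cleaves the 2-OMe, which the 3-OMe buttresses out of plane (more basic oxygen, strain relief), in preference to the in-plane 6-OMe, and the resulting chelate resists a second cleavage.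

Step 3
Reactants: 5 3-(benzyloxy)-4-methoxybenzaldehyde
Product: 7 3-(benzyloxy)-4-methoxyphenol, via 3-(benzyloxy)-4-methoxyphenyl formate 6 (not isolated)
Conditions: mCPBA (1.3 equiv), CH2Cl2, 0 °C → rt; aq. NaHCO3 wash; then K2CO3 (cat.), MeOH, rt
Reagents that add atoms: mCPBA O=C(OO)c1cccc(Cl)c1
Why: Baeyer–Villiger (Dakin-type) oxidation; the electron-rich aryl group migrates in preference to hydrogen, and mild methanolysis cleaves formate 6.

Step 4
Reactants: 7 3-(benzyloxy)-4-methoxyphenol
Product: 8 2,4-bis(benzyloxy)-1-methoxybenzene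
Conditions: BnBr (1.2 equiv), K2CO3 (1.5 equiv), DMF, 60 °C
Reagents that add atoms: benzyl bromide BrCc1ccccc1
Why: Williamson ether synthesis (SN2 of the phenoxide on a benzylic bromide).

Step 5
Reactants: 8 2,4-bis(benzyloxy)-1-methoxybenzene
Product: 9 1-[2,4-bis(benzyloxy)-5-methoxyphenyl]ethan-1-one
Conditions: Ac2O (1.5 equiv), Sc(OTf)3 (5 mol %), MeNO2, rt
Reagents that add atoms: acetic anhydride CC(=O)OC(C)=O
Why: Catalytic Friedel–Crafts acylation; C5 is ortho to one benzyloxy group and para to the other (C3 is flanked on both sides, C6 is activated only by OMe), and a catalytic triflate avoids the stoichiometric Lewis acid that would cleave the benzyl ethers.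

Step 6
Reactants: 9 1-[2,4-bis(benzyloxy)-5-methoxyphenyl]ethan-1-one
Product: 11 2-[2,4-bis(benzyloxy)-5-methoxyphenyl]-2-oxoacetaldehyde, via glyoxal hydrate 10 (not isolated)
Conditions: SeO2 (1.3 equiv), 1,4-dioxane/H2O (30:1), 95 °C; filter; then toluene, Dean–Stark
Reagents that add atoms: selenium dioxide O=[Se]=O; water O
Why: Riley oxidation of an aryl methyl ketone to the arylglyoxal, which forms as hydrate 10 and is dried azeotropically to the free aldehyde.

Step 7
Reactants: 4 2-hydroxy-3,4,6-trimethoxybenzaldehyde; 11 2-[2,4-bis(benzyloxy)-5-methoxyphenyl]-2-oxoacetaldehyde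
Product: 13 2-[2,4-bis(benzyloxy)-5-methoxyphenyl]-3-hydroxy-5,7,8-trimethoxy-4H-chromen-4-one, via 2-hydroxy-1,3-diketone 12 (not isolated)
Conditions: [Cp*Rh(MeCN)3](SbF6)2 (5 mol %), CsOPiv (20 mol %), PivOH (1 equiv), 4 Å MS, DCE, 70 °C, 11 (1.3 equiv) added over 4 h; then TsOH·H2O (10 mol %), 70 °C
Reagents that add atoms: none
Why: Proposed new method: hydroxyl-directed, carboxylate-assisted Rh(III) activation of the aldehydic C–H of 4 gives a five-membered acyl-rhodacycle; the chelating, highly electrophilic aldehyde C=O of 11 binds the cationic Rh and inserts into the Rh–acyl bond (a directed cross-acyloin, i.e. hydroacylation of C=O); PivOH protonates the Rh alkoxide to release 12 and turn the catalyst over; 12 then closes by attack of the phenol on the aryl ketone and loss of water, an irreversible step that pulls the reversible insertion forward and fixes O1 on the hydroxyl that directed the C–H activation, so only the 5,7,8-pattern can form; the closest known reaction types are Cp*Rh(III) annulations of salicylaldehydes with alkynes and carbene precursors to chromones and Rh(III)–aryl 1,2-additions to activated aldehydes, whereas insertion of an aldehyde into the acyl–Rh bond of a salicylaldehyde-derived rhodacycle has not been shown.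

Step 8
Reactants: 13 2-[2,4-bis(benzyloxy)-5-methoxyphenyl]-3-hydroxy-5,7,8-trimethoxy-4H-chromen-4-one
Product: 14 2-(2,4-dihydroxy-5-methoxyphenyl)-3,5-dihydroxy-7,8-dimethoxy-4H-chromen-4-one
Conditions: BCl3 (8 equiv), C6HMe5 (5 equiv), CH2Cl2, −78 → 0 °C; then H2O
Reagents that add atoms: none
Why: BCl3 ether cleavage; pentamethylbenzene traps the benzyl cations (Friedel–Crafts), and only the 5-OMe, chelated to boron through the C4 carbonyl, is demethylated (peri-chelation-directed demethylation), while the 7-, 8- and 5'-OMe groups survive at or below 0 °C.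

**Compound list**
1 | 1,2,3,5-tetramethoxybenzene | COc1cc(OC)c(OC)c(OC)c1 | starting material
2 | N-methyl-N-[(2,3,4,6-tetramethoxyphenyl)methylidene]methanaminium chloride (not isolated) | COc1cc(OC)c(C=[N+](C)C)c(OC)c1OC.[Cl-] | intermediate
3 | 2,3,4,6-tetramethoxybenzaldehyde | COc1cc(OC)c(C=O)c(OC)c1OC | intermediate
4 | 2-hydroxy-3,4,6-trimethoxybenzaldehyde | COc1cc(OC)c(C=O)c(O)c1OC | intermediate
5 | 3-(benzyloxy)-4-methoxybenzaldehyde (O-benzylisovanillin) | COc1ccc(C=O)cc1OCc1ccccc1 | starting material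
6 | 3-(benzyloxy)-4-methoxyphenyl formate (not isolated) | COc1ccc(OC=O)cc1OCc1ccccc1 | intermediate
7 | 3-(benzyloxy)-4-methoxyphenol | COc1ccc(O)cc1OCc1ccccc1 | intermediate
8 | 2,4-bis(benzyloxy)-1-methoxybenzene | COc1ccc(OCc2ccccc2)cc1OCc1ccccc1 | intermediate
9 | 1-[2,4-bis(benzyloxy)-5-methoxyphenyl]ethan-1-one | CC(=O)c1cc(OC)c(OCc2ccccc2)cc1OCc1ccccc1 | intermediate
10 | 1-[2,4-bis(benzyloxy)-5-methoxyphenyl]-2,2-dihydroxyethan-1-one, the glyoxal hydrate (not isolated) | OC(O)C(=O)c1cc(OC)c(OCc2ccccc2)cc1OCc1ccccc1 | intermediate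
11 | 2-[2,4-bis(benzyloxy)-5-methoxyphenyl]-2-oxoacetaldehyde | O=CC(=O)c1cc(OC)c(OCc2ccccc2)cc1OCc1ccccc1 | intermediate
12 | 1-[2,4-bis(benzyloxy)-5-methoxyphenyl]-2-hydroxy-3-(2-hydroxy-3,4,6-trimethoxyphenyl)propane-1,3-dione (not isolated; C2 forms racemic and is lost on dehydration) | COc1cc(OC)c(C(=O)C(O)C(=O)c2cc(OC)c(OCc3ccccc3)cc2OCc2ccccc2)c(O)c1OC | intermediate
13 | 2-[2,4-bis(benzyloxy)-5-methoxyphenyl]-3-hydroxy-5,7,8-trimethoxy-4H-chromen-4-one | COc1cc(-c2oc3c(OC)c(OC)cc(OC)c3c(=O)c2O)c(OCc2ccccc2)cc1OCc1ccccc1 | intermediate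
14 | 2-(2,4-dihydroxy-5-methoxyphenyl)-3,5-dihydroxy-7,8-dimethoxy-4H-chromen-4-one (no stereocentres) | COc1cc(-c2oc3c(OC)c(OC)cc(O)c3c(=O)c2O)c(O)cc1O | target

**Totals**
Total step count: 8 (steps 1–2 ring-A branch, steps 3–6 ring-B branch, steps 7–8 after convergence).
Longest linear sequence: 6 steps (5 → 7 → 8 → 9 → 11 → 13 → 14).

**Three steps most likely to fail**

Step 5 (Friedel–Crafts acetylation). The risk is acid-promoted loss or migration of a benzyl group, above all the one that ends up ortho to the new ketone. The fallback sets out from 8 and returns to the route at 9, and replaces electrophilic acylation by cross-coupling. NBS (MeCN, 0 °C) brominates the same C5 position to give 1,5-bis(benzyloxy)-2-bromo-4-methoxybenzene F1. Stille coupling with tributyl(1-ethoxyvinyl)stannane (Pd(PPh3)4, toluene, 100 °C) gives 1,5-bis(benzyloxy)-2-(1-ethoxyethenyl)-4-methoxybenzene F2. 1 M HCl/THF at rt hydrolyses the enol ether to 9, and no Lewis acid meets the benzyl ethers.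

Step 7 (proposed new step). The risks are decarbonylation of the acyl-rhodium, a reversible or slow C=O insertion, inhibition of the catalyst by the chelating flavonol, and self-condensation of 11. The fallback is the classical chalcone–flavone–flavonol sequence, all known chemistry; it sets out from 1 and 8 and returns to the route at 13. Friedel–Crafts acetylation of 1 (AcCl, AlCl3, Et2O), with in situ cleavage of the buttressed ortho-methoxy group, gives 1-(2-hydroxy-3,4,6-trimethoxyphenyl)ethan-1-one F3. Vilsmeier–Haack formylation of 8 (POCl3, DMF) gives 2,4-bis(benzyloxy)-5-methoxybenzaldehyde F4. Claisen–Schmidt condensation of the two (KOH, EtOH, rt) gives (E)-3-[2,4-bis(benzyloxy)-5-methoxyphenyl]-1-(2-hydroxy-3,4,6-trimethoxyphenyl)prop-2-en-1-one F5. Algar–Flynn–Oyamada oxidation is avoided because 6'-alkoxy chalcones give aurones; instead I2 (cat.) in DMSO at 120 °C closes and dehydrogenates the chalcone to 2-[2,4-bis(benzyloxy)-5-methoxyphenyl]-5,7,8-trimethoxy-4H-chromen-4-one F6. DMDO (acetone/CH2Cl2, 0 °C) gives the racemic, necessarily cis-fused 2-[2,4-bis(benzyloxy)-5-methoxyphenyl]-2,3-epoxy-5,7,8-trimethoxychroman-4-one F7, which opens with catalytic TsOH to flavonol 13.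

Step 8 (one-pot global deprotection). The risk is that the boron chelate between the free 3-OH and the C4 carbonyl slows the 5-O-demethylation, or that forcing it also cleaves the 5'-OMe next to the freed 4'-OH. The fallback sets out from 13 and returns to the route at 14, and separates the two events by mechanism. Hydrogenolysis (H2 1 atm, 10 % Pd/C, EtOAc/MeOH, rt) removes both benzyl groups to give 2-(2,4-dihydroxy-5-methoxyphenyl)-3-hydroxy-5,7,8-trimethoxy-4H-chromen-4-one F8. AlCl3 (5 equiv) in MeCN at 50 °C, then aq. HCl, cleaves only the peri-chelated 5-OMe to give 14.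

**Further compounds**
F1 | step 5 | 1,5-bis(benzyloxy)-2-bromo-4-methoxybenzene | COc1cc(Br)c(OCc2ccccc2)cc1OCc1ccccc1
F2 | step 5 | 1,5-bis(benzyloxy)-2-(1-ethoxyethenyl)-4-methoxybenzene | CCOC(=C)c1cc(OC)c(OCc2ccccc2)cc1OCc1ccccc1
F3 | step 7 | 1-(2-hydroxy-3,4,6-trimethoxyphenyl)ethan-1-one | COc1cc(OC)c(C(C)=O)c(O)c1OC
F4 | step 7 | 2,4-bis(benzyloxy)-5-methoxybenzaldehyde | COc1cc(C=O)c(OCc2ccccc2)cc1OCc1ccccc1
F5 | step 7 | (E)-3-[2,4-bis(benzyloxy)-5-methoxyphenyl]-1-(2-hydroxy-3,4,6-trimethoxyphenyl)prop-2-en-1-one | COc1cc(OC)c(C(=O)/C=C/c2cc(OC)c(OCc3ccccc3)cc2OCc2ccccc2)c(O)c1OC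
F6 | step 7 | 2-[2,4-bis(benzyloxy)-5-methoxyphenyl]-5,7,8-trimethoxy-4H-chromen-4-one | COc1cc(-c2cc(=O)c3c(OC)cc(OC)c(OC)c3o2)c(OCc2ccccc2)cc1OCc1ccccc1
F7 | step 7 | 2-[2,4-bis(benzyloxy)-5-methoxyphenyl]-2,3-epoxy-5,7,8-trimethoxychroman-4-one (racemic, cis-fused, one enantiomer drawn) | O=C1[C@@H]2O[C@]2(c3cc(OC)c(OCc4ccccc4)cc3OCc3ccccc3)Oc2c(OC)c(OC)cc(OC)c12
F8 | step 8 | 2-(2,4-dihydroxy-5-methoxyphenyl)-3-hydroxy-5,7,8-trimethoxy-4H-chromen-4-one | COc1cc(-c2oc3c(OC)c(OC)cc(OC)c3c(=O)c2O)c(O)cc1O
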